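Two questions stood on this flask, and I took both through one ratio.

1. whether the average number of monomer units in a chain (chains begun, living or dead) reaches 40 by 12 min (yes / no)
2. average number of monomer units in a chain (chains begun, living or dead) at 12 min

| flask | J | G | remark | time |
|---|---|---|---|---|
| ash | 0.48 M | 3.9 mM | run made earlier |  |
| larch | 0.48 M | 15 mM | run made earlier |  |
| elm | 0.72 M | 7.7 mM | run made earlier |  |
| flask | 0.48 M | 7.7 mM |  | 12 min |

| run | time / min | Q / % | J / % |
|---|---|---|---|
| ash | 1.00 | 1.1 | 96.7 |
| ash | 2.00 | 3.5 | 94.8 |
| ash | 3.00 | 6.6 | 90.9 |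
| ash | 5.00 | 15.5 | 84.2 |
| ash | 8.00 | 25.7 | 71.6 |
| ash | 15.0 | 51.4 | 45.3 |
| larch | 2.50 | 17.3 | 82.2 |
| larch | 5.00 | 43.0 | 56.3 |
| larch | 8.00 | 67.5 | 31.6 |
| larch | 10.0 | 77.0 | 20.3 |
| larch | 12.0 | 84.7 | 13.2 |
| larch | 15.0 | 91.5 | 8.7 |
| elm | 1.00 | 2.4 | 98.1 |
| elm | 2.00 | 7.9 | 91.4 |
| elm | 4.00 | 22.2 | 78.6 |
| elm | 8.00 | 49.8 | 47.1 |
| elm | 15.0 | 80.2 | 19.0 |

(each reading ± 1 percentage point)

- the average divides the monomer in chains by the number of chains begun, living and dead together
- steps thought possible: J + G -> D + Q; J + D -> Q + D; J -> X; J + G -> E
- the earlier runs do not show the number of chains; that part of a forecast is a guess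

I began by dividing J by G down the recipes. For the flask this gave ρ = 62.3, the moles of J charged per mole of G charged. Each chain takes one G through J + G → D + Q, so G is the limiting reagent for chain starts, with J far more plentiful.

The length is then fρ/b, where f is the share of the J charged that stands as Q and b is the share of the G charged that has begun chains. At one end, b equals one and the length is the floor fρ. At the other end, a smaller b lifts the length above that floor.

The larch row has ρ = 32.0, under the 40 wanted, and the ash row has 123, above it. The flask lies between them, and its floor reaches the wanted length at f = 64.2%.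

The elm row has the flask's G. Interpolating its Q readings to 12 min gave me f = 67.2%, though elm carries more J, so this is my estimate for the flask. My floor was therefore 41.9, higher than the wanted length, and I answered yes.

The forecast said yes with 44 units, holding that “nearly all G has reacted”. Its length is higher than my floor.

The flask gave yes, with 52.9 units at 12.0 min, longer than the forecast's length.

    J + G → D + Q (k = 0.490 /M/min)
    J + D → Q + D, rate k2*[D]*[J] (k = 20.0 /M/min)
    J → X (k = 0.00250 /min)
    J + G → E (k = 0.0860 /M/min)

At that time the flask held D at 0.00584 M, so b was 75.9%. Multiplying ρ by its Q of 64.3% makes a floor of 40.1, and dividing by b returns 52.9 units. In the elm run ρ was 93.5, and the Q reading of 80.2% at 15.0 min gave a floor of 75.0 units.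

Readings and results are simulated with constants of no real substance; noise was put on by code.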